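## Retrosynthetic overview

1. The target comes from its bis-benzyl ether by hydrogenolysis. The 2,6-cis-oxane comes from axial hydride opening of a 5-aryl-6,8-dioxabicyclo[3.2.1]octane ketal. Cleaving C1–O6 sets C1 and frees the C6-OH.
2. The bicyclic ketal is made in one flask. An aryllithium adds to an unprotected dihydroxy-δ-lactone (C1–aryl bond) to give the open-chain keto-triol. Acid then closes the oxane ring (O5) and the 1,3-dioxolane ring (O6) together on C1.
3. The lactone comes from acid unmasking of a statin-type acetonide tert-butyl ester. The C6 carbinol comes from Felkin reduction of a benzyl ketone.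
4. The benzyl ketone comes from the commercial (4R,6S)-6-formyl-dioxane acetate (C1–C6, with C3 and C5 already set) and a 4-(benzyloxy)benzyl Grignard reagent, oxidised in the same flask.
5. Ring order: a transient δ-lactone forms and is opened again, then oxane and dioxolane form at once, then the dioxolane is cut reductively and the oxane stays.

Assumption: the statin side-chain aldehyde, 4-(benzyloxy)benzyl chloride and 1-(benzyloxy)-4-bromo-2-methoxybenzene are bought as catalogue chemicals. Positions use heptane numbering, with C1 bearing the guaiacyl ring and C7 the CH2 of the 4-hydroxyphenyl ring.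

## Route

**Step 1**
Reactants: 1 tert-butyl 2-[(4R,6S)-6-formyl-2,2-dimethyl-1,3-dioxan-4-yl]acetate; 2 4-(benzyloxy)benzyl chloride
Product: 5 tert-butyl 2-[(4R,6S)-6-{[4-(benzyloxy)phenyl]acetyl}-2,2-dimethyl-1,3-dioxan-4-yl]acetate, via [4-(benzyloxy)benzyl]magnesium chloride 3 (not isolated), via chloromagnesium alkoxide of the C6-epimeric secondary alcohols 4 (not isolated)
Conditions: 2, Mg turnings, 2-MeTHF, 0 °C; add to 1, THF, −78 °C; then PhS(Cl)=N-t-Bu (1.5 equiv), −78 °C → rt; aq NH4Cl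
Reagents that add atoms: none
Why: Chemoselective Grignard addition to the aldehyde (the tert-butyl ester is inert at −78 °C) followed by Mukaiyama sulfinimidoyl chloride oxidation of the magnesium alkoxide (O–S bond formation, then intramolecular H abstraction by nitrogen) gives the ketone in one flask, so the unselective C6 carbinol centre is erased at once and C5 is kept because enolisation goes to the benzylic C7 side.

**Step 2**
Reactants: 5 tert-butyl 2-[(4R,6S)-6-{[4-(benzyloxy)phenyl]acetyl}-2,2-dimethyl-1,3-dioxan-4-yl]acetate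
Product: 6 tert-butyl 2-[(4R,6S)-6-{(1S)-2-[4-(benzyloxy)phenyl]-1-hydroxyethyl}-2,2-dimethyl-1,3-dioxan-4-yl]acetate
Conditions: L-Selectride (1.3 equiv), THF, −78 °C; then aq NaOH, H2O2, 0 °C
Reagents that add atoms: none
Why: In this polar Felkin–Anh ketone reduction the bulky, non-chelating hydride attacks anti to the C5–O bond of the dioxane, which gives the 5,6-syn (threo) alcohol and so sets C6 as S (dr ≥ 10:1 expected) while the tert-butyl ester is untouched.

**Step 3**
Reactants: 6 tert-butyl 2-[(4R,6S)-6-{(1S)-2-[4-(benzyloxy)phenyl]-1-hydroxyethyl}-2,2-dimethyl-1,3-dioxan-4-yl]acetate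
Product: 8 (4R,6S)-6-{(1S)-2-[4-(benzyloxy)phenyl]-1-hydroxyethyl}-4-hydroxyoxan-2-one, via (3R,5S,6S)-7-[4-(benzyloxy)phenyl]-3,5,6-trihydroxyheptanoic acid 7 (not isolated)
Conditions: TFA–CH2Cl2–H2O (20:78:2), 0 °C → rt; aq NaHCO3
Reagents that add atoms: none
Why: Acidolysis of the acetonide and of the tert-butyl ester (E1 loss of isobutene) gives trihydroxy acid 7, which closes spontaneously through O5 to the six-membered lactone (statin-type δ-lactonisation, favoured over the seven-membered ring through O6) without touching a stereocentre.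

**Step 4 (key step)**
Reactants: 8 (4R,6S)-6-{(1S)-2-[4-(benzyloxy)phenyl]-1-hydroxyethyl}-4-hydroxyoxan-2-one; 9 1-(benzyloxy)-4-bromo-2-methoxybenzene
Product: 12 (1S,3R,5S,7S)-5-[4-(benzyloxy)-3-methoxyphenyl]-7-[4-(benzyloxy)benzyl]-6,8-dioxabicyclo[3.2.1]octan-3-ol (7-exo benzyl; 3-OH equatorial, anti to the O6–C7 bridge), via [4-(benzyloxy)-3-methoxyphenyl]lithium 10 (not isolated), via open-chain (3R,5S,6S)-1-[4-(benzyloxy)-3-methoxyphenyl]-7-[4-(benzyloxy)phenyl]-3,5,6-trihydroxyheptan-1-one 11 (not isolated)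
Conditions: 9 (3.4 equiv), n-BuLi (3.3 equiv), THF, −78 °C; add 8, −78 °C; then MsOH (4 equiv), 4 Å MS, −78 °C → rt
Reagents that add atoms: none
Why: In this aryllithium–lactone addition (C-aryl glycoside type) followed by brevicomin-type dehydrative bicycloketalisation, two equivalents of 10 turn both hydroxyls into alkoxides (which blocks E1cB loss of the β-oxygen), the third adds once to the carbonyl, acid releases the electron-rich aryl ketone as open-chain 11, and O5 and O6 then close the oxane and 1,3-dioxolane rings on C1 in the same operation, the bridge allowing only one configuration (S) at the new ketal centre as dictated by C5.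

**Step 5**
Reactants: 12 (1S,3R,5S,7S)-5-[4-(benzyloxy)-3-methoxyphenyl]-7-[4-(benzyloxy)benzyl]-6,8-dioxabicyclo[3.2.1]octan-3-ol
Product: 13 (2R,4S,6S)-2-[4-(benzyloxy)-3-methoxyphenyl]-6-{(1S)-2-[4-(benzyloxy)phenyl]-1-hydroxyethyl}oxan-4-ol
Conditions: Et3SiH (3 equiv), BF3·OEt2 (2.5 equiv), CH2Cl2–MeCN (1:1), −78 → −40 °C; aq NaHCO3
Reagents that add atoms: none
Why: In this ionic (silane/Lewis acid) reduction of a bicyclic ketal, ionisation of the strained dioxolane C1–O6 bond leaves the aryl-stabilised six-membered oxocarbenium half-chair with the C5 side chain pseudo-equatorial and the C3 oxygen pseudo-axial, and axial hydride delivery sets C1 as R (2,6-cis, 4-OH axial) and frees the C6 hydroxyl.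

**Step 6**
Reactants: 13 (2R,4S,6S)-2-[4-(benzyloxy)-3-methoxyphenyl]-6-{(1S)-2-[4-(benzyloxy)phenyl]-1-hydroxyethyl}oxan-4-ol
Product: 14 rhoiptelol B, (2S,4S,6R)-2-[(1S)-1-hydroxy-2-(4-hydroxyphenyl)ethyl]-6-(4-hydroxy-3-methoxyphenyl)oxan-4-ol
Conditions: H2 (1 atm), 10 % Pd/C, EtOAc, rt, stopped at full conversion
Reagents that add atoms: none
Why: Catalytic hydrogenolysis cleaves the two primary aryl benzyl ethers much faster than the secondary cyclic benzylic C1–O bond in neutral EtOAc, and no stereocentre is affected.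

## Compound list

1 | tert-butyl 2-[(4R,6S)-6-formyl-2,2-dimethyl-1,3-dioxan-4-yl]acetate | CC(C)(C)OC(=O)C[C@H]1C[C@@H](C=O)OC(C)(C)O1 | starting material
2 | 4-(benzyloxy)benzyl chloride | ClCc1ccc(OCc2ccccc2)cc1 | starting material
3 | [4-(benzyloxy)benzyl]magnesium chloride | Cl[Mg]Cc1ccc(OCc2ccccc2)cc1 | intermediate
4 | chloromagnesium alkoxide of tert-butyl 2-[(4R,6S)-6-{2-[4-(benzyloxy)phenyl]-1-hydroxyethyl}-2,2-dimethyl-1,3-dioxan-4-yl]acetate (both C6 epimers) | CC(C)(C)OC(=O)C[C@H]1C[C@@H](C(O[Mg]Cl)Cc2ccc(OCc3ccccc3)cc2)OC(C)(C)O1 | intermediate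
5 | tert-butyl 2-[(4R,6S)-6-{[4-(benzyloxy)phenyl]acetyl}-2,2-dimethyl-1,3-dioxan-4-yl]acetate | CC(C)(C)OC(=O)C[C@H]1C[C@@H](C(=O)Cc2ccc(OCc3ccccc3)cc2)OC(C)(C)O1 | intermediate
6 | tert-butyl 2-[(4R,6S)-6-{(1S)-2-[4-(benzyloxy)phenyl]-1-hydroxyethyl}-2,2-dimethyl-1,3-dioxan-4-yl]acetate | CC(C)(C)OC(=O)C[C@H]1C[C@@H]([C@@H](O)Cc2ccc(OCc3ccccc3)cc2)OC(C)(C)O1 | intermediate
7 | (3R,5S,6S)-7-[4-(benzyloxy)phenyl]-3,5,6-trihydroxyheptanoic acid | OC(=O)C[C@H](O)C[C@H](O)[C@@H](O)Cc1ccc(OCc2ccccc2)cc1 | intermediate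
8 | (4R,6S)-6-{(1S)-2-[4-(benzyloxy)phenyl]-1-hydroxyethyl}-4-hydroxyoxan-2-one | O=C1C[C@H](O)C[C@@H]([C@@H](O)Cc2ccc(OCc3ccccc3)cc2)O1 | intermediate
9 | 1-(benzyloxy)-4-bromo-2-methoxybenzene | COc1cc(Br)ccc1OCc1ccccc1 | starting material
10 | [4-(benzyloxy)-3-methoxyphenyl]lithium | [Li]c1ccc(OCc2ccccc2)c(OC)c1 | intermediate
11 | (3R,5S,6S)-1-[4-(benzyloxy)-3-methoxyphenyl]-7-[4-(benzyloxy)phenyl]-3,5,6-trihydroxyheptan-1-one | COc1cc(ccc1OCc1ccccc1)C(=O)C[C@H](O)C[C@H](O)[C@@H](O)Cc1ccc(OCc2ccccc2)cc1 | intermediate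
12 | (1S,3R,5S,7S)-5-[4-(benzyloxy)-3-methoxyphenyl]-7-[4-(benzyloxy)benzyl]-6,8-dioxabicyclo[3.2.1]octan-3-ol | COc1cc(ccc1OCc1ccccc1)[C@]12C[C@H](O)C[C@H](O1)[C@H](Cc1ccc(OCc3ccccc3)cc1)O2 | intermediate
13 | (2R,4S,6S)-2-[4-(benzyloxy)-3-methoxyphenyl]-6-{(1S)-2-[4-(benzyloxy)phenyl]-1-hydroxyethyl}oxan-4-ol | COc1cc([C@H]2C[C@H](O)C[C@@H]([C@@H](O)Cc3ccc(OCc4ccccc4)cc3)O2)ccc1OCc1ccccc1 | intermediate
14 | rhoiptelol B | COc1cc([C@H]2C[C@H](O)C[C@@H]([C@@H](O)Cc3ccc(O)cc3)O2)ccc1O | target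

## Step count and risks

Total step count: 6. Longest linear sequence: 6 (1 → 5 → 6 → 8 → 12 → 13 → 14).

**Step 4 is the most likely to fail.** 10 may enolise the lactone or add twice. Acid may also expel the C3 hydroxyl (enone formation or Ferrier-type ionisation) before the ketal closes. The fallback sets out from 6 and comes back at 12. It makes the C1–aryl bond at the aldehyde oxidation level with the acetonide still in place. DIBAL-H (CH2Cl2, −78 °C) reduces the tert-butyl ester to the acetonide aldehyde F1. 10 adds to it to give the C1-epimeric benzylic alcohols F2. MnO2 oxidises only the electron-rich benzylic carbinol to the acetonide aryl ketone F3. CSA in wet CH2Cl2 then removes the acetonide and closes the same two rings to 12.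

**Step 5 is second.** The electron-rich 2-aryl-oxane can re-ionise and be over-reduced to the open-chain C1H2 compound. C1–O8 cleavage would give an oxepane, and the C3 hydroxyl can be lost. The fallback sets out from 12 and comes back at 14. It replaces ketal reduction by alkene hydrogenation and resets C3.
- Dess–Martin oxidation gives the bicyclic keto ketal F4.
- A trace of DBU opens it by retro-oxa-Michael reaction to the 6-aryl-dihydropyranone F5.
- H2/Pd–C adds to C1=C2 from the face opposite the C5 side chain (2,6-cis) and removes both benzyl groups, giving the cis-oxan-4-one bisphenol F6.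
- Excess L-Selectride (THF, −78 °C) attacks equatorially and delivers the axial C3 alcohol 14.

**Step 1 is third.** 3 is prone to Wurtz coupling. The magnesium alkoxide 4 may react sluggishly with the oxidant, and the enolisable benzyl ketone may be sulfenylated. The fallback sets out from 1 and comes back at 5, and it needs no oxidation after the C–C bond formation. Pinnick oxidation gives the dioxane carboxylic acid F7. CDI and MeNHOMe·HCl give the Weinreb amide F8, which takes up 3 only once to give 5.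

## Further compounds

F1 | step 4 | acetonide aldehyde, 2-[(4R,6S)-6-{(1S)-2-[4-(benzyloxy)phenyl]-1-hydroxyethyl}-2,2-dimethyl-1,3-dioxan-4-yl]acetaldehyde | O=CC[C@H]1C[C@@H]([C@@H](O)Cc2ccc(OCc3ccccc3)cc2)OC(C)(C)O1
F2 | step 4 | C1-epimeric benzylic alcohols, 1-[4-(benzyloxy)-3-methoxyphenyl]-2-[(4S,6S)-6-{(1S)-2-[4-(benzyloxy)phenyl]-1-hydroxyethyl}-2,2-dimethyl-1,3-dioxan-4-yl]ethan-1-ol | COc1cc(ccc1OCc1ccccc1)C(O)C[C@H]1C[C@@H]([C@@H](O)Cc2ccc(OCc3ccccc3)cc2)OC(C)(C)O1
F3 | step 4 | acetonide aryl ketone, 1-[4-(benzyloxy)-3-methoxyphenyl]-2-[(4R,6S)-6-{(1S)-2-[4-(benzyloxy)phenyl]-1-hydroxyethyl}-2,2-dimethyl-1,3-dioxan-4-yl]ethan-1-one | COc1cc(ccc1OCc1ccccc1)C(=O)C[C@H]1C[C@@H]([C@@H](O)Cc2ccc(OCc3ccccc3)cc2)OC(C)(C)O1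
F4 | step 5 | bicyclic keto ketal, (1S,5S,7S)-5-[4-(benzyloxy)-3-methoxyphenyl]-7-[4-(benzyloxy)benzyl]-6,8-dioxabicyclo[3.2.1]octan-3-one | COc1cc(ccc1OCc1ccccc1)[C@]12CC(=O)C[C@H](O1)[C@H](Cc1ccc(OCc3ccccc3)cc1)O2
F5 | step 5 | 6-aryl-dihydropyranone, (2S)-6-[4-(benzyloxy)-3-methoxyphenyl]-2-{(1S)-2-[4-(benzyloxy)phenyl]-1-hydroxyethyl}-2,3-dihydro-4H-pyran-4-one | COc1cc(ccc1OCc1ccccc1)C1=CC(=O)C[C@@H]([C@@H](O)Cc2ccc(OCc3ccccc3)cc2)O1
F6 | step 5 | cis-oxan-4-one bisphenol, (2S,6R)-2-[(1S)-1-hydroxy-2-(4-hydroxyphenyl)ethyl]-6-(4-hydroxy-3-methoxyphenyl)oxan-4-one | COc1cc([C@H]2CC(=O)C[C@@H]([C@@H](O)Cc3ccc(O)cc3)O2)ccc1O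
F7 | step 1 | dioxane carboxylic acid, (4S,6R)-6-(2-tert-butoxy-2-oxoethyl)-2,2-dimethyl-1,3-dioxane-4-carboxylic acid | CC(C)(C)OC(=O)C[C@H]1C[C@@H](C(=O)O)OC(C)(C)O1
F8 | step 1 | Weinreb amide, tert-butyl 2-[(4R,6S)-6-[methoxy(methyl)carbamoyl]-2,2-dimethyl-1,3-dioxan-4-yl]acetate | CC(C)(C)OC(=O)C[C@H]1C[C@@H](C(=O)N(C)OC)OC(C)(C)O1
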